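Ring atoms are numbered from the alkylidene carbon C1. The cyclohexane is closed at its most hindered bond, between C3 (quaternary: methyl and polyene chain) and C2 (the CH bearing the 3-hydroxypropyl arm). C3 and the neighbouring tertiary carbinol C4 are read as the two carbons of a tetrasubstituted epoxide; C1, C2 and the hydroxypropyl arm with its oxygen are read as a 3,4-dihydro-2H-pyran. In an acyclic epoxy polyene carrying this cyclic enol ether, a Lewis acid triggers anti opening of the epoxide by the enol ether carbon: one operation forges the ring, the quaternary centre, the carbinol and the C2 stereocentre. The pyran is later unzipped into enal and hydroxypropyl arm.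

Key step: step 15

Assumption: the (R)-configured phosphoric acid of step 1 is taken to give the 4R alcohol with an enal as it does with aryl aldehydes (otherwise its mirror image is used), and the propanal silyl enol ether 33 is taken as purchasable as an E/Z mixture.

**Fragment 1 (polyene chain)**

Step 1
Reactants: 1 3-methylbut-2-enal; 2 allenylboronic acid pinacol ester
Product: 4 (4R)-6-methylhept-5-en-1-yn-4-ol, via borate ester 3 (not isolated)
Conditions: (R)-TRIP phosphoric acid (10 mol%), 4 Å MS, toluene, 0 °C; aq. work-up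
Reagents that add atoms: none
Why: Chiral-phosphoric-acid-catalysed propargylboration, in which the allenylboronate transfers its γ-carbon through a closed six-membered transition state held by the catalyst, so that only 1,2-addition occurs and the R carbinol centre is set by enantioface selection.

Step 2
Reactants: 4 (4R)-6-methylhept-5-en-1-yn-4-ol
Product: 5 tert-butyldimethylsilyl ether of 4
Conditions: TBSCl, imidazole, DMF, rt
Reagents that add atoms: tert-butyldimethylsilyl chloride CC(C)(C)[Si](C)(C)Cl
Why: Standard silylation of the secondary alcohol; the ether masks the allylic hydroxyl, which would otherwise direct the later titanium epoxidation to the wrong alkene.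

Step 3
Reactants: 5 silyl ether
Product: 7 (1E,4R)-4-(tert-butyldimethylsilyloxy)-1-iodo-2,6-dimethylhepta-1,5-diene, via alkenylalane 6 (not isolated)
Conditions: Me3Al, Cp2ZrCl2 (25 mol%), CH2Cl2, 0 °C to rt; then I2, THF, −30 °C
Reagents that add atoms: trimethylaluminium C[Al](C)C; iodine II
Why: Zirconium-catalysed carboalumination adds methyl and aluminium syn across the terminal alkyne with aluminium at the terminus, and iodinolysis with retention should give the E trisubstituted alkenyl iodide; the trisubstituted alkene is inert.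

Step 4
Reactants: 7 alkenyl iodide; 8 (4-bromobut-1-yn-1-yl)trimethylsilane
Product: 11 (5E,8R)-8-(tert-butyldimethylsilyloxy)-6,10-dimethylundeca-5,9-dien-1-yne, via organozinc bromide 9 (not isolated), via silylated enyne 10 (not isolated)
Conditions: 8, Zn dust, LiCl, THF, 50 °C; then 7, Pd(PPh3)4 (5 mol%), THF, rt; then K2CO3, MeOH, rt
Reagents that add atoms: none
Why: Negishi sp2–sp3 cross-coupling (zinc insertion into the primary bromide, then palladium catalysis) proceeds with retention of the E geometry, and methanolysis removes the alkynyl silane.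

Step 5
Reactants: 11 terminal enyne; 12 oxirane
Product: 15 (3E,7E,10R)-10-(tert-butyldimethylsilyloxy)-4,8,12-trimethyltrideca-3,7,11-trien-1-ol, via alkenylalane 13 (not isolated), via lithium alanate 14 (not isolated)
Conditions: Me3Al, Cp2ZrCl2 (25 mol%), CH2Cl2, rt; volatiles removed; n-BuLi, THF/hexane, −78 to 0 °C; oxirane, 0 °C to rt
Reagents that add atoms: trimethylaluminium C[Al](C)C
Why: A second carboalumination sets the next E trisubstituted alkene, and the lithium alanate formed with n-BuLi should transfer its alkenyl group to oxirane with retention (alkenylalanate opening of an epoxide).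

Step 6
Reactants: 15 homoallylic alcohol
Product: 16 (3E,7E,10R)-10-(tert-butyldimethylsilyloxy)-1-iodo-4,8,12-trimethyltrideca-3,7,11-triene
Conditions: PPh3, imidazole, I2, CH2Cl2, 0 °C
Reagents that add atoms: iodine II
Why: Garegg–Samuelsson (Appel-type) iodination of the primary alcohol under imidazole buffering, which spares the allylic silyl ether.

**Fragment 2 (dihydropyran core)**

Step 7
Reactants: 17 3,4-dihydro-2H-pyran; 12 oxirane
Product: 19 2-(3,4-dihydro-2H-pyran-6-yl)ethan-1-ol, via lithiated dihydropyran 18 (not isolated)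
Conditions: t-BuLi, THF/pentane, −78 to 0 °C; then oxirane, −78 °C to rt
Reagents that add atoms: none
Why: Kinetic α-lithiation of the cyclic enol ether at the vinylic carbon next to oxygen, then ring opening of oxirane by the alkenyllithium.

Step 8
Reactants: 19 dihydropyranyl ethanol
Product: 20 6-(2-iodoethyl)-3,4-dihydro-2H-pyran
Conditions: PPh3, imidazole, I2 (premixed), Et2O/MeCN, 0 °C
Reagents that add atoms: iodine II
Why: Garegg–Samuelsson iodination; the phosphine–iodine adduct is preformed so that the enol ether meets neither free iodine nor acid.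

Step 9
Reactants: 20 iodide; 21 ethyl 3-oxobutanoate
Product: 22 ethyl 2-acetyl-4-(3,4-dihydro-2H-pyran-6-yl)butanoate
Conditions: Cs2CO3, DMF, rt (21 in excess)
Reagents that add atoms: none
Why: Acetoacetic ester C-alkylation of the soft enolate by the primary iodide; the new stereocentre is destroyed in the next step.

Step 10
Reactants: 22 α-substituted β-keto ester
Product: 24 ethyl (2Z)-2-[2-(3,4-dihydro-2H-pyran-6-yl)ethyl]-3-(trifluoromethylsulfonyloxy)but-2-enoate, via sodium enolate 23 (not isolated)
Conditions: NaH, THF, 0 °C; then PhNTf2, 0 °C to rt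
Reagents that add atoms: N-phenylbis(trifluoromethanesulfonimide) O=S(=O)(N(c1ccccc1)S(=O)(=O)C(F)(F)F)C(F)(F)F
Why: The sodium enolate is chelated between ketone and ester oxygens, so O-triflation of the ketone-derived oxygen should give the Z enol triflate (triflate syn to the ester).

**Union and completion**

Step 11
Reactants: 16 chain iodide; 24 Z enol triflate
Product: 26 ethyl (2Z,6E,10E,13R)-13-(tert-butyldimethylsilyloxy)-2-[2-(3,4-dihydro-2H-pyran-6-yl)ethyl]-3,7,11,15-tetramethylhexadeca-2,6,10,14-tetraenoate, via alkylzinc iodide 25 (not isolated)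
Conditions: 16, Zn dust, LiCl, THF, 40 °C; then 24, PdCl2(dppf) (5 mol%), THF, 50 °C
Reagents that add atoms: none
Why: Negishi coupling of the alkylzinc iodide is stereoretentive at the enol triflate carbon, so the polyene chain ends syn to the ester and the methyl group syn to the dihydropyranylethyl arm (Z tetrasubstituted alkene).

Step 12
Reactants: 26 tetrasubstituted enoate
Product: 27 (2Z,6E,10E,13R)-13-(tert-butyldimethylsilyloxy)-2-[2-(3,4-dihydro-2H-pyran-6-yl)ethyl]-3,7,11,15-tetramethylhexadeca-2,6,10,14-tetraen-1-ol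
Conditions: iBu2AlH, CH2Cl2, −78 to −20 °C; aq. Rochelle salt
Reagents that add atoms: none
Why: 1,2-Reduction of the conjugated ester by the aluminium hydride; alkene geometry and enol ether are untouched.

Step 13
Reactants: 27 Z allylic alcohol
Product: 28 (2S,3R)-epoxy alcohol (oxirane C2 bears CH2OH and the dihydropyranylethyl arm; C3 bears methyl and the chain)
Conditions: Ti(OiPr)4 (10 mol%), L-(+)-diethyl tartrate (12 mol%), t-BuOOH, 4 Å MS, CH2Cl2, −25 °C
Reagents that add atoms: tert-butyl hydroperoxide CC(C)(C)OO
Why: Sharpless asymmetric epoxidation: the titanium tartrate binds the allylic hydroxyl, so of five alkenes only the tetrasubstituted one is epoxidised, and L-(+)-tartrate delivers oxygen to the face that gives the (2S,3R) epoxide (the sense known for nerol); both future ring stereocentres C3 and C4 are set here.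

Step 14
Reactants: 28 epoxy alcohol
Product: 30 (2R,3R)-2-[2-(3,4-dihydro-2H-pyran-6-yl)ethyl]-2,3-dimethyl-3-[(3E,7E,10R)-10-(tert-butyldimethylsilyloxy)-4,8,12-trimethyltrideca-3,7,11-trien-1-yl]oxirane, via epoxy mesylate 29 (not isolated)
Conditions: MsCl, Et3N, THF, −20 °C; filter; then LiBHEt3, −20 to 0 °C
Reagents that add atoms: none
Why: Mesylation, then SN2 displacement of the primary sulfonate by hydride, turns the directing hydroxymethyl group into the C4 methyl group; the fully substituted epoxide carbons should resist the hydride.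

Step 15
Reactants: 30 epoxy polyene with dihydropyran
Product: 32 (2R,3R,4R)-4-hydroxy-2-(3-hydroxypropyl)-3,4-dimethyl-3-[(3E,7E,10R)-10-(tert-butyldimethylsilyloxy)-4,8,12-trimethyltrideca-3,7,11-trien-1-yl]cyclohexan-1-one, via pyranylium aluminate 31 (not isolated)
Conditions: MeAlCl2 (1.5 equiv), CH2Cl2, −78 °C; then aq. NaH2PO4/THF, 0 °C
Reagents that add atoms: water O
Why: Lewis-acid-promoted epoxide-opening cation–olefin cyclization terminated by an enol ether (closest known type: the epoxy-polyene cyclization promoted by an alkylaluminium chloride): MeAlCl2 binds the epoxide oxygen, C5 of the dihydropyran attacks the distal epoxide carbon with inversion while the oxygen stays on the proximal carbon, and the pyranylium ion is hydrolysed on work-up to the ketone and the free hydroxypropyl arm. The cyclohexane closes in the 6-endo mode with respect to both partners (both epoxide carbons and both enol ether carbons become ring atoms); attack at the proximal epoxide carbon would be a 5-endo-trig closure and is geometrically disfavoured. The quaternary C3 is set by stereospecific anti opening of the (2R,3R) epoxide and C4 keeps its configuration, so their relative and absolute configuration come from the Z alkene geometry and the Sharpless step. C2 is set in a chair transition state with the departing oxygen and the polyene chain equatorial, in which the ring-locked Z enol ether holds the future hydroxypropyl carbons equatorial, cis to the C3 methyl and the C4 hydroxyl; the same isomer is the all-equatorial, thermodynamically preferred ketone, so enolisation cannot erode it. The step needs the enol ether to win over the three trisubstituted alkenes and over pinacol-type shifts: it is by far the strongest π-nucleophile, it sits six atoms from the electrophilic carbon, and MeAlCl2 scavenges protons that would hydrolyse it.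

Step 16
Reactants: 32 keto diol; 33 trimethyl(prop-1-en-1-yloxy)silane
Product: 35 (2Z)-2-[(2S,3R,4R)-4-hydroxy-2-(3-hydroxypropyl)-3,4-dimethyl-3-[(3E,7E,10R)-10-(tert-butyldimethylsilyloxy)-4,8,12-trimethyltrideca-3,7,11-trien-1-yl]cyclohexylidene]propanal, via pyranyl aldehyde 34 (not isolated)
Conditions: 33 (3 equiv), Me3SiOTf (0.3 equiv), CH2Cl2, −78 to −40 °C; then DBU, MeOH, 0 °C
Reagents that add atoms: none
Why: Mukaiyama-type addition of the aldehyde-derived silyl enol ether to the six-membered oxocarbenium ion formed when the δ-hydroxy ketone closes to its hemiketal and ionises, followed by base-induced E1cB expulsion of the ring oxygen, which reopens the pyran to the hydroxypropyl arm and the tetrasubstituted enal; because the tethered alkoxide can re-add and leave again the geometry is thermodynamic, and the Z isomer (small formyl group, not methyl, facing the substituted C2) is expected to prevail.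

Step 17
Reactants: 35 silyl-protected enal
Product: 36 target compound CNP0270422.1
Conditions: HF·pyridine, pyridine, THF, 0 °C to rt
Reagents that add atoms: none
Why: Fluoride cleaves the silyl ether under buffered conditions that should spare the acid-labile allylic alcohol and the enal.

**Compound list**

1 | 3-methylbut-2-enal | CC(C)=CC=O | starting material
2 | 4,4,5,5-tetramethyl-2-(propa-1,2-dien-1-yl)-1,3,2-dioxaborolane (allenylboronic acid pinacol ester) | C=C=CB1OC(C)(C)C(C)(C)O1 | starting material
3 | 4,4,5,5-tetramethyl-2-{[(4R)-6-methylhept-5-en-1-yn-4-yl]oxy}-1,3,2-dioxaborolane | CC(C)=C[C@H](OB1OC(C)(C)C(C)(C)O1)CC#C | intermediate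
4 | (4R)-6-methylhept-5-en-1-yn-4-ol | CC(C)=C[C@H](O)CC#C | intermediate
5 | tert-butyldimethyl{[(4R)-6-methylhept-5-en-1-yn-4-yl]oxy}silane | CC(C)=C[C@H](O[Si](C)(C)C(C)(C)C)CC#C | intermediate
6 | dimethyl[(1E,4R)-4-(tert-butyldimethylsilyloxy)-2,6-dimethylhepta-1,5-dien-1-yl]alane | CC(C)=C[C@H](O[Si](C)(C)C(C)(C)C)C/C(C)=C/[Al](C)C | intermediate
7 | (1E,4R)-4-(tert-butyldimethylsilyloxy)-1-iodo-2,6-dimethylhepta-1,5-diene | CC(C)=C[C@H](O[Si](C)(C)C(C)(C)C)C/C(C)=C/I | intermediate
8 | (4-bromobut-1-yn-1-yl)trimethylsilane | C[Si](C)(C)C#CCCBr | starting material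
9 | [4-(trimethylsilyl)but-3-yn-1-yl]zinc bromide | C[Si](C)(C)C#CCC[Zn]Br | intermediate
10 | (5E,8R)-8-(tert-butyldimethylsilyloxy)-6,10-dimethyl-1-(trimethylsilyl)undeca-5,9-dien-1-yne | CC(C)=C[C@H](O[Si](C)(C)C(C)(C)C)C/C(C)=C/CCC#C[Si](C)(C)C | intermediate
11 | (5E,8R)-8-(tert-butyldimethylsilyloxy)-6,10-dimethylundeca-5,9-dien-1-yne | CC(C)=C[C@H](O[Si](C)(C)C(C)(C)C)C/C(C)=C/CCC#C | intermediate
12 | oxirane | C1CO1 | starting material
13 | dimethyl[(1E,5E,8R)-8-(tert-butyldimethylsilyloxy)-2,6,10-trimethylundeca-1,5,9-trien-1-yl]alane | CC(C)=C[C@H](O[Si](C)(C)C(C)(C)C)C/C(C)=C/CC/C(C)=C/[Al](C)C | intermediate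
14 | lithium butyl(dimethyl)[(1E,5E,8R)-8-(tert-butyldimethylsilyloxy)-2,6,10-trimethylundeca-1,5,9-trien-1-yl]aluminate | CC(C)=C[C@H](O[Si](C)(C)C(C)(C)C)C/C(C)=C/CC/C(C)=C/[Al-](C)(C)CCCC.[Li+] | intermediate
15 | (3E,7E,10R)-10-(tert-butyldimethylsilyloxy)-4,8,12-trimethyltrideca-3,7,11-trien-1-ol | CC(C)=C[C@H](O[Si](C)(C)C(C)(C)C)C/C(C)=C/CC/C(C)=C/CCO | intermediate
16 | (3E,7E,10R)-10-(tert-butyldimethylsilyloxy)-1-iodo-4,8,12-trimethyltrideca-3,7,11-triene | CC(C)=C[C@H](O[Si](C)(C)C(C)(C)C)C/C(C)=C/CC/C(C)=C/CCI | intermediate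
17 | 3,4-dihydro-2H-pyran | C1=COCCC1 | starting material
18 | (3,4-dihydro-2H-pyran-6-yl)lithium | [Li]C1=CCCCO1 | intermediate
19 | 2-(3,4-dihydro-2H-pyran-6-yl)ethan-1-ol | OCCC1=CCCCO1 | intermediate
20 | 6-(2-iodoethyl)-3,4-dihydro-2H-pyran | ICCC1=CCCCO1 | intermediate
21 | ethyl 3-oxobutanoate | CCOC(=O)CC(C)=O | starting material
22 | ethyl 2-acetyl-4-(3,4-dihydro-2H-pyran-6-yl)butanoate (racemic) | CCOC(=O)C(CCC1=CCCCO1)C(C)=O | intermediate
23 | sodium (Z)-enolate of 22 (chelated) | CCOC(=O)/C(CCC1=CCCCO1)=C(/C)[O-].[Na+] | intermediate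
24 | ethyl (2Z)-2-[2-(3,4-dihydro-2H-pyran-6-yl)ethyl]-3-(trifluoromethylsulfonyloxy)but-2-enoate | CCOC(=O)/C(CCC1=CCCCO1)=C(/C)OS(=O)(=O)C(F)(F)F | intermediate
25 | [(3E,7E,10R)-10-(tert-butyldimethylsilyloxy)-4,8,12-trimethyltrideca-3,7,11-trien-1-yl]zinc iodide | CC(C)=C[C@H](O[Si](C)(C)C(C)(C)C)C/C(C)=C/CC/C(C)=C/CC[Zn]I | intermediate
26 | ethyl (2Z,6E,10E,13R)-13-(tert-butyldimethylsilyloxy)-2-[2-(3,4-dihydro-2H-pyran-6-yl)ethyl]-3,7,11,15-tetramethylhexadeca-2,6,10,14-tetraenoate | CC(C)=C[C@H](O[Si](C)(C)C(C)(C)C)C/C(C)=C/CC/C(C)=C/CC/C(C)=C(\C(=O)OCC)CCC1=CCCCO1 | intermediate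
27 | (2Z,6E,10E,13R)-13-(tert-butyldimethylsilyloxy)-2-[2-(3,4-dihydro-2H-pyran-6-yl)ethyl]-3,7,11,15-tetramethylhexadeca-2,6,10,14-tetraen-1-ol | CC(C)=C[C@H](O[Si](C)(C)C(C)(C)C)C/C(C)=C/CC/C(C)=C/CC/C(C)=C(\CO)CCC1=CCCCO1 | intermediate
28 | [(2S,3R)-2-[2-(3,4-dihydro-2H-pyran-6-yl)ethyl]-3-methyl-3-[(3E,7E,10R)-10-(tert-butyldimethylsilyloxy)-4,8,12-trimethyltrideca-3,7,11-trien-1-yl]oxiran-2-yl]methanol | CC(C)=C[C@H](O[Si](C)(C)C(C)(C)C)C/C(C)=C/CC/C(C)=C/CC[C@@]1(C)O[C@]1(CO)CCC1=CCCCO1 | intermediate
29 | methanesulfonate of 28 | CC(C)=C[C@H](O[Si](C)(C)C(C)(C)C)C/C(C)=C/CC/C(C)=C/CC[C@@]1(C)O[C@]1(COS(C)(=O)=O)CCC1=CCCCO1 | intermediate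
30 | (2R,3R)-2-[2-(3,4-dihydro-2H-pyran-6-yl)ethyl]-2,3-dimethyl-3-[(3E,7E,10R)-10-(tert-butyldimethylsilyloxy)-4,8,12-trimethyltrideca-3,7,11-trien-1-yl]oxirane | CC(C)=C[C@H](O[Si](C)(C)C(C)(C)C)C/C(C)=C/CC/C(C)=C/CC[C@@]1(C)O[C@]1(C)CCC1=CCCCO1 | intermediate
31 | bicyclic pyranylium ion with the C4 oxygen bound as dichloro(methyl)aluminate (zwitterion) | CC(C)=C[C@H](O[Si](C)(C)C(C)(C)C)C/C(C)=C/CC/C(C)=C/CC[C@]1(C)[C@H]2CCC[O+]=C2CC[C@@]1(C)O[Al-](C)(Cl)Cl | intermediate
32 | (2R,3R,4R)-4-hydroxy-2-(3-hydroxypropyl)-3,4-dimethyl-3-[(3E,7E,10R)-10-(tert-butyldimethylsilyloxy)-4,8,12-trimethyltrideca-3,7,11-trien-1-yl]cyclohexan-1-one | CC(C)=C[C@H](O[Si](C)(C)C(C)(C)C)C/C(C)=C/CC/C(C)=C/CC[C@]1(C)[C@@H](CCCO)C(=O)CC[C@@]1(C)O | intermediate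
33 | trimethyl(prop-1-en-1-yloxy)silane (E/Z mixture) | CC=CO[Si](C)(C)C | starting material
34 | 2-(octahydro-2H-chromen-8a-yl)propanal adduct (ring oxygen β to the aldehyde; configuration at the two new centres open) | CC(C)=C[C@H](O[Si](C)(C)C(C)(C)C)C/C(C)=C/CC/C(C)=C/CC[C@]1(C)[C@H]2CCCOC2(C(C)C=O)CC[C@@]1(C)O | intermediate
35 | (2Z)-2-[(2S,3R,4R)-4-hydroxy-2-(3-hydroxypropyl)-3,4-dimethyl-3-[(3E,7E,10R)-10-(tert-butyldimethylsilyloxy)-4,8,12-trimethyltrideca-3,7,11-trien-1-yl]cyclohexylidene]propanal | CC(C)=C[C@H](O[Si](C)(C)C(C)(C)C)C/C(C)=C/CC/C(C)=C/CC[C@]1(C)[C@@H](CCCO)/C(=C(/C)C=O)CC[C@@]1(C)O | intermediate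
36 | (2Z)-2-[(2S,3R,4R)-4-hydroxy-3-[(3E,7E,10R)-10-hydroxy-4,8,12-trimethyltrideca-3,7,11-trien-1-yl]-2-(3-hydroxypropyl)-3,4-dimethylcyclohexylidene]propanal | CC(C)=C[C@H](O)C/C(C)=C/CC/C(C)=C/CC[C@]1(C)[C@@H](CCCO)/C(=C(/C)C=O)CC[C@@]1(C)O | target

**Step count and risks**

Total step count: 17. Longest linear sequence: 13 steps (steps 1 to 6, then 11 to 17).

Steps most likely to fail:

1. Step 15. The Lewis acid may ionise the tetrasubstituted epoxide without participation of the enol ether; the open tertiary cation can then undergo a pinacol-type 1,2-shift, lose a proton to an allylic alcohol, or be captured by the nearest chain alkene. The pyranylium ion may also be trapped by that alkene before the quench. Fallback: the ring closure is moved one step earlier and run on the epoxy mesylate 29, isolated instead of being reduced. Its electron-withdrawing mesyloxymethyl group disfavours positive charge on the proximal epoxide carbon, so opening should occur only at the distal carbon with enol ether assistance. MeAlCl2 in CH2Cl2 at −78 °C with a MeOH/Et3N quench should give the bicyclic methyl ketal mesylate F1. LiBHEt3 then removes the sulfonate through the spiro-epoxide to give the methyl ketal F2, and pyridinium tosylate in wet acetone hydrolyses F2 to 32, where the route is rejoined.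

2. Step 16. The bicyclic oxocarbenium ion may lose a proton to the tetrasubstituted enol ether faster than it captures the silyl enol ether, the aldehyde adduct may react further, and the elimination may give the enal as a mixture of geometric isomers. Fallback: setting out from 32, a Horner–Wadsworth–Emmons olefination with the potassium salt of diethyl (1-cyanoethyl)phosphonate (t-BuOK, THF, reflux) gives the alkylidene nitrile F3; the Z isomer is separated and the other recycled by iodine-catalysed equilibration. Reduction with iBu2AlH at −78 °C and mild acidic hydrolysis of the aldimine returns to 35.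

3. Step 13. The titanium-bound epoxy alkoxide may be opened prematurely by the pendant enol ether (ring closure while the hydroxymethyl group is still present), or the enol ether may add the hydroperoxide under the Lewis-acidic conditions. Fallback: setting out from 27, the titanium tartrate template is replaced by a different catalyst class, a hydroxyl-directed vanadium epoxidation (VO(OiPr)3, a C2-symmetric chiral bishydroxamic acid ligand, cumene hydroperoxide, toluene, 0 °C). It binds only the allylic hydroxyl and exposes the product to no Lewis-acidic alkoxide. It returns directly at 28 and no new compound is formed (F0).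

Further compounds
F1 | step 15 | bicyclic methyl ketal with C4 hydroxyl and C4 mesyloxymethyl group | CC(C)=C[C@H](O[Si](C)(C)C(C)(C)C)C/C(C)=C/CC/C(C)=C/CC[C@]1(C)[C@H]2CCCOC2(OC)CC[C@@]1(COS(C)(=O)=O)O
F2 | step 15 | bicyclic methyl ketal with C4 hydroxyl and C4 methyl group | CC(C)=C[C@H](O[Si](C)(C)C(C)(C)C)C/C(C)=C/CC/C(C)=C/CC[C@]1(C)[C@H]2CCCOC2(OC)CC[C@@]1(C)O
F3 | step 16 | (2Z)-2-cyclohexylidenepropanenitrile analogue of 35 | CC(C)=C[C@H](O[Si](C)(C)C(C)(C)C)C/C(C)=C/CC/C(C)=C/CC[C@]1(C)[C@@H](CCCO)/C(=C(/C)C#N)CC[C@@]1(C)O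
F0 | step 13 | none | none
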